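## The problem

The target (55) is a 36-membered macrolactone, a single ring in which the ester links C1 to O35, with a 2-hexyl branch at C35 and a methyl group at C3. The chain carries nine secondary hydroxyls (C5, C9, C13, C17, C21, C25, C27, C29, C33) and twelve stereocentres (3R, 5R, 9R, 13S, 17S, 21R, 25S, 27S, 29S, 33S, 35R, 36S). The carbinols at C5, C9, C13, C17, C21 and C25 are 1,5-related and cannot control one another, so each must come from a reagent or an enantiopure building block. Relay is possible only in two places: C25 can set C29 (1,5-anti) and C29 then C27 (1,3-anti), and C35 can set C33 (1,3-anti) if both sit on one ring, whereas C36 (methyl against butyl) is too weakly biased to set C35. Of ten oxygens only O35 is acylated, so it must be told apart from nine other secondary hydroxyls. The lactone next to the free 33-hydroxyl is prone to acyl migration and translactonisation under base, and the α-branched aldehyde needed for C35 must not epimerise. The enabling feature is the segment O35, C35, C34, C33, C32, C31: it maps onto a 2-substituted 2,3-dihydro-4H-pyran-4-one with O35 as ring oxygen, C33 as the carbonyl and C31 as the enol-ether carbon, a latent aldehyde.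

## Retrosynthesis

Ring and last operations. Target 55 is traced to the heptakis-silyl ether 54 and to the macrocyclic alkene 53, which still has the C30=C31 double bond and two PMB ethers (O25, O33). Cutting C30=C31 (olefin metathesis) and O35–C1 (esterification) gives diene ester 52, hence acid 50 and alcohol 11. A direct Wittig union of a C31 aldehyde with a C1–C30 ylide was rejected: the ylide carbon C30 would sit next to the C29 oxygen and β-eliminate. Esterifying first and closing the ring by metathesis also avoids a high-dilution lactonisation at the hindered C35 carbinol. The forward reactions must give ring closure over oligomerisation, and hydrogenation without loss of the allylic C29 oxygen.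

Pyran template. Alcohol 11 comes from lactol 10 by Wittig methylenation, which opens the ring and frees O35 as the only hydroxyl. Lactol 10 comes from enol ether 9, alcohol 8 and enone 7. Cutting C34–C35 and O35–C31 of 7 gives (S)-2-methylhexanal 4 and diene 5 (hetero-Diels–Alder). This cut was preferred to two successive allylations because one catalytic step sets C35, the ring then sets C33, and the ring oxygen protects O35 at no cost. The forward reaction must show catalyst-controlled facial selectivity on an α-branched aldehyde.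

Aldehyde 4. It is traced through ester 3 to methyl (S)-3-hydroxy-2-methylpropanoate 1 by cutting C37–C38 (copper-catalysed coupling with a propyl Grignard reagent). C36 comes from the chiral pool.

East end of the acid. Acid 50 is traced through alcohol 49, octakis-silyl ether 48 and diol 47 to aldol 46. Cutting C28–C29 gives methyl ketone 43 and acrolein 44. The C25 PMB ether controls C29 (1,5-anti boron aldol), the new hydroxyl then controls C27 (1,3-anti reduction), and acrolein supplies the metathesis alkene. Ketone 43 comes from ketal 42 and alcohol 41.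

1,5-Polyol. Alcohol 41 is the desulfurised form of pentakis-dithiane 40. Each dithiane carbon (C7, C11, C15, C19, C23) is cut on both sides. This traces 40 to epoxide 38, silyl dithiane 23 and ketal epoxide 22, and 38 back through epoxides 35, 32 and 28 to epoxide 17, each time with 23 and (S)- or (R)-epichlorohydrin (24, 29). Each carbinol is therefore bought enantiopure. One flask forms two C–C bonds, silylates the previous oxygen by Brook rearrangement and delivers the next epoxide. The cost is one late removal of five dithianes.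

Terminal epoxides. Epoxide 17 (C1–C6) comes from aldehyde 14, made by ozonolysis of silyl ether 13 of (R)-citronellol 12, which supplies C3. Epoxide 22 (C24–C28) comes from aldehyde 19 and ester 18. Both epoxides are made by organocatalytic α-chlorination, reduction and ring closure.

## Roads not taken

Alternative 1: The cut is at C9–C10, C12–C13, C17–C18 and C20–C21, around the locally C2-symmetric C9–C21 core. In the forward step a γ-borylated allylborane, made in the flask, adds first to a pivalate-protected five-carbon hydroxy aldehyde and then twice to a five-carbon dialdehyde. This gives the (E,E)-diene tetraol bis-pivalate A1 (C5–C25).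
- Merits: four stereocentres and four C–C bonds in one operation; the alkenes disappear on hydrogenation.
- Weak points: the target is not symmetric beyond C9–C21 (C5 is syn to C9, C25 is anti to C21, and the two ends carry different appendages), so the identical ends of A1 must be differentiated statistically. Four free hydroxyls still need protection. Two reagent-controlled additions per molecule turn any enantiomeric leakage into diastereomers. O35 is not addressed.
- Comparison: for C9–C21 this road is shorter than the chosen one (one step against four linchpin steps). The chosen plan offers instead a directional chain with no statistical step, carbinols taken from enantiopure epichlorohydrin, silyl groups placed by the coupling itself, and the pyran that singles out O35.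

Alternative 2: The cut is the C14–C15 bond of a seco ester with two methyl-capped alkynes. In the forward step the molybdenum alkylidyne Mo(CC6H4OMe)(OSiPh3)3 A3 closes the 36-membered cycloalkyne A2, which is then hydrogenated.
- Merits: a very tolerant ring closure without E/Z or isomerisation problems, and two halves of similar size joined first by esterification.
- Weak points: the step creates no stereocentre and presupposes a seco ester in which O35 has already been told apart from nine silylated hydroxyls, which is the problem the pyran solves. Two propynyl groups must be installed, one next to the silylated C13 carbinol, where bulk slows metathesis.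
- Comparison: as a ring closure it is at least as reliable as the olefin metathesis used here, and probably better. The chosen plan gains because its two vinyl groups come from steps needed anyway (lactol methylenation, acrolein aldol) and because esterification plus metathesis is also the fragment union.

Alternative 3: The cut is at C26–C27 and C24–C25, with the lactol bond O27–C23. In the forward step the aldolase DERA adds two C2 aldehyde units to an α-chloro C2 aldehyde and the product closes to lactol A4.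
- Merits: the 25,27-syn pair is formed in one aqueous step from commodity aldehydes with enzymatic selectivity.
- Weak points: it covers six carbons and two of twelve stereocentres. C23 arrives as an aldehyde that must be joined to C22 and deoxygenated. The C28 chloride, β to oxygen, must be displaced by carbon, and C29 is still unset. The ring oxygen is O27, so the ring differentiates nothing that matters.
- Comparison: for C25/C27 it is shorter and more selective than the aldol–reduction pair used here. The chosen plan gains because C25 comes with the chain, C29 and C27 are set in two steps that also install the ring-closing alkene, and neither end needs homologation.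

Key step: step 3

Remarks on the chemistry:
- Chain intermediates are described with the carbon numbers of the target (C1 = lactone carbonyl). TBS = tert-butyldimethylsilyl, PMB = 4-methoxybenzyl.
- Assumption: the sense of induction of the chromium catalyst (step 3) and of the imidazolidinone catalysts (steps 10 and 12) is taken from their behaviour with simple unbranched aldehydes. Both mirror-image forms of each catalyst are available, and the antipode is used if the first run shows the opposite sense.
- The lithio reagent 25 cannot be stored. It first forms in step 13 and is made afresh from 23 and t-BuLi, in the same way, at the start of each of steps 14–17.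

## Steps

Step 1
Reactants: 1 methyl (S)-3-hydroxy-2-methylpropanoate
Product: 3 methyl (S)-2-methylhexanoate, via primary triflate 2 (not isolated)
Conditions: Tf2O, 2,6-lutidine, CH2Cl2, −78 °C; then n-PrMgCl, CuBr·SMe2 (10 mol %), Et2O, −40 → 0 °C
Reagents that add atoms: n-propylmagnesium chloride, CCC[Mg]Cl
Why: Triflation followed by copper-catalysed Grignard cross-coupling of the primary triflate forms C37–C38 at the CH2 group, so the adjacent stereocentre (C36) is not touched; the fast coupling at low temperature should spare the ester.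

Step 2
Reactants: 3 methyl (S)-2-methylhexanoate
Product: 4 (S)-2-methylhexanal
Conditions: i-Bu2AlH (1.05 equiv), CH2Cl2, −78 °C; aq. potassium sodium tartrate work-up
Reagents that add atoms: none
Why: Partial ester reduction stops at the aluminium hemiacetal, which gives the aldehyde on work-up; the aldehyde is used at once so that the α-centre does not enolise.

Step 3
Reactants: 4 (S)-2-methylhexanal; 5 (E)-1-methoxy-3-(trimethylsilyloxy)buta-1,3-diene
Product: 7 (R)-2-[(S)-hexan-2-yl]-2,3-dihydro-4H-pyran-4-one, via silyl enol ether cycloadduct 6 (not isolated)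
Conditions: (R,R)-(salen)CrCl (5 mol %; trivalent chromium; salen = N,N′-bis(3,5-di-tert-butylsalicylidene)cyclohexane-1,2-diamine dianion), 4 Å molecular sieves, t-BuOMe, −30 °C; then CF3CO2H (cat.), CH2Cl2, 0 °C
Reagents that add atoms: none
Why: The Lewis-acidic trivalent chromium centre binds the formyl oxygen of 4 and the electron-rich diene 5 adds to the activated C=O in a concerted, asynchronous [4+2] cycloaddition (a stepwise Mukaiyama aldol and ring closure would give the same adduct). The closest known reaction type is the chromium–salen catalysed hetero-Diels–Alder reaction of 1-methoxy-3-silyloxybutadienes with aliphatic aldehydes, which is also documented for α-stereogenic aldehydes under catalyst control. The six-membered oxacycle (O35, C35, C34, C33, C32, C31) closes by [4+2] cycloaddition with formation of C34–C35 and O35–C31, and acid then cleaves the silyl enol ether of 6 and expels methanol to leave enone 7. The only new stereocentre, C35, is controlled by the chiral salen ligand, which should expose the Re face of the bound aldehyde and give 35R; C36 is carried over from 4. The step needs facial selectivity at C35 against the Felkin preference of the aldehyde (the target has the 35,36-anti, anti-Felkin arrangement), and the small steric difference between methyl and butyl at C36 is what allows the catalyst to dominate. Regiochemistry is fixed by the polarity of the diene, whose nucleophilic terminus C34 bonds to the carbonyl carbon. Low temperature, a non-basic medium and sieves protect the α-stereocentre of 4 from enolisation.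

Step 4
Reactants: 7 (R)-2-[(S)-hexan-2-yl]-2,3-dihydro-4H-pyran-4-one
Product: 8 (2R,4R)-2-[(S)-hexan-2-yl]-3,4-dihydro-2H-pyran-4-ol
Conditions: NaBH4, CeCl3·7H2O, MeOH, −78 °C
Reagents that add atoms: none
Why: Luche 1,2-reduction; hydride attacks the enone carbonyl axially on the half-chair that holds the C35 side chain equatorial, which should give the equatorial alcohol cis to the side chain, i.e. the 33,35-anti diol of the target.

Step 5
Reactants: 8 (2R,4R)-2-[(S)-hexan-2-yl]-3,4-dihydro-2H-pyran-4-ol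
Product: 9 (2R,4R)-2-[(S)-hexan-2-yl]-4-[(4-methoxybenzyl)oxy]-3,4-dihydro-2H-pyran
Conditions: NaH, 4-MeOC6H4CH2Cl, n-Bu4NI (cat.), DMF, 0 °C → rt
Reagents that add atoms: 4-methoxybenzyl chloride, COc1ccc(CCl)cc1
Why: Williamson etherification under basic conditions avoids acid-induced allylic ionisation of the glycal-like alcohol; a benzyl-type ether at O33 cannot migrate to O35 or β-eliminate easily in the later Wittig step and is removed by the late hydrogenolysis.

Step 6
Reactants: 9 (2R,4R)-2-[(S)-hexan-2-yl]-4-[(4-methoxybenzyl)oxy]-3,4-dihydro-2H-pyran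
Product: 10 (4R,6R)-6-[(S)-hexan-2-yl]-4-[(4-methoxybenzyl)oxy]oxan-2-ol (anomer mixture)
Conditions: Ph3P·HBr (5 mol %), THF/H2O (10:1), rt
Reagents that add atoms: water, O
Why: Acid-catalysed hydration of the cyclic enol ether: protonation at C32 gives the oxocarbenium ion at C31, which water traps to the 2-deoxy lactol; the mild phosphonium salt should leave the allylic C33 ether in place.

Step 7
Reactants: 10 (4R,6R)-6-[(S)-hexan-2-yl]-4-[(4-methoxybenzyl)oxy]oxan-2-ol
Product: 11 (4S,6R,7S)-4-[(4-methoxybenzyl)oxy]-7-methylundec-1-en-6-ol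
Conditions: Ph3PCH3Br, KOt-Bu, THF, 0 °C → rt
Reagents that add atoms: methyltriphenylphosphonium bromide, C[P+](c1ccccc1)(c1ccccc1)c1ccccc1.[Br-]
Why: Wittig methylenation of the lactol through its open hydroxy-aldehyde form gives the C31 vinyl group and releases O35 as the only free hydroxyl of the fragment; no stereocentre is touched.

Step 8
Reactants: 12 (R)-citronellol
Product: 13 (R)-tert-butyl[(3,7-dimethyloct-6-en-1-yl)oxy]dimethylsilane
Conditions: TBSCl, imidazole, CH2Cl2, rt
Reagents that add atoms: tert-butyldimethylsilyl chloride, CC(C)(C)[Si](C)(C)Cl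
Why: Standard silylation; C1 is carried as a silyl ether because an ester would not survive the lithiated dithianes used later.

Step 9
Reactants: 13 (R)-tert-butyl[(3,7-dimethyloct-6-en-1-yl)oxy]dimethylsilane
Product: 14 (R)-6-[(tert-butyldimethylsilyl)oxy]-4-methylhexanal
Conditions: O3, CH2Cl2, −78 °C; then PPh3, −78 °C → rt
Reagents that add atoms: ozone, [O-][O+]=O
Why: Ozonolysis of the trisubstituted alkene with reductive work-up gives the C6 aldehyde and acetone; the C3 stereocentre from citronellol is remote and unaffected.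

Step 10
Reactants: 14 (R)-6-[(tert-butyldimethylsilyl)oxy]-4-methylhexanal
Product: 17 tert-butyldimethyl{(3S)-3-methyl-4-[(2S)-oxiran-2-yl]butoxy}silane (C1–C6 epoxide), via α-chloro aldehyde 15 (not isolated), via chlorohydrin 16 (not isolated)
Conditions: (5R)-5-benzyl-2,2,3-trimethylimidazolidin-4-one·CF3CO2H (10 mol %), 2,3,4,5,6,6-hexachlorocyclohexa-2,4-dienone, acetone, −30 °C; then NaBH4, EtOH, 0 °C; then KOH (aq), rt
Reagents that add atoms: none
Why: Enamine-catalysed α-chlorination sets the C5–Cl bond under catalyst control; borohydride gives the chlorohydrin and hydroxide closes the epoxide by intramolecular SN2 displacement with inversion at C5, so the new C5–O bond has the configuration of the target.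

Step 11
Reactants: 18 ethyl 3-(2-methyl-1,3-dioxolan-2-yl)propanoate
Product: 19 3-(2-methyl-1,3-dioxolan-2-yl)propanal
Conditions: i-Bu2AlH, CH2Cl2, −78 °C
Reagents that add atoms: none
Why: Partial reduction of the ester to the aldehyde; the ketal is inert to the hydride.

Step 12
Reactants: 19 3-(2-methyl-1,3-dioxolan-2-yl)propanal
Product: 22 (R)-2-methyl-2-(oxiran-2-ylmethyl)-1,3-dioxolane (C24–C28 epoxide), via α-chloro aldehyde 20 (not isolated), via chlorohydrin 21 (not isolated)
Conditions: (5S)-5-benzyl-2,2,3-trimethylimidazolidin-4-one·CF3CO2H (10 mol %), 2,3,4,5,6,6-hexachlorocyclohexa-2,4-dienone, acetone, −30 °C; then NaBH4, EtOH, 0 °C; then KOH (aq), rt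
Reagents that add atoms: none
Why: Same α-chlorination, reduction and ring closure as in step 10 with the mirror-image catalyst; inversion at C25 on ring closure gives the C25–O configuration of the target, and C27 travels as a ketal.

Step 13
Reactants: 17 C1–C6 epoxide; 23 2-(tert-butyldimethylsilyl)-1,3-dithiane; 24 (S)-epichlorohydrin
Product: 28 C1–C10 epoxide (C9–C10 oxirane; C7 dithiane; O1 and O5 silylated), via lithiated silyl dithiane 25 (not isolated), via C7 lithio dithiane 26 (not isolated), via C9 chlorohydrin alkoxide 27 (not isolated)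
Conditions: 23, t-BuLi, Et2O, −78 → −45 °C; 17, −78 → −25 °C; then 24 (3 equiv), HMPA, THF, −78 °C → rt
Reagents that add atoms: none
Why: Three-component dithiane linchpin coupling: lithio reagent 25, formed from 23 and t-BuLi, opens epoxide 17 at C6, HMPA triggers the 1,4-Brook rearrangement that moves silicon to O5 and leaves a new carbanion at C7, and this opens (S)-epichlorohydrin at its epoxide CH2. The chlorohydrin alkoxide then closes to the C9–C10 epoxide without any bond change at the carbinol carbon, so C9 is taken unchanged from the chiral pool.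

Step 14
Reactants: 28 C1–C10 epoxide; 23 2-(tert-butyldimethylsilyl)-1,3-dithiane; 29 (R)-epichlorohydrin
Product: 32 C1–C14 epoxide (C13–C14 oxirane; dithianes at C7 and C11), via C11 lithio dithiane 30 (not isolated), via C13 chlorohydrin alkoxide 31 (not isolated)
Conditions: 23, t-BuLi, Et2O, −78 → −45 °C; 28, −78 → −25 °C; then 29 (3 equiv), HMPA, THF, −78 °C → rt
Reagents that add atoms: none
Why: Second linchpin cycle by the mechanism of step 13: lithio reagent 25, made afresh from 23 and t-BuLi, opens 28 at C10, the Brook shift silylates O9 and leaves the C11 carbanion, and (R)-epichlorohydrin supplies C12–C14 with the C13 configuration of the target.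

Step 15
Reactants: 32 C1–C14 epoxide; 23 2-(tert-butyldimethylsilyl)-1,3-dithiane; 24 (S)-epichlorohydrin
Product: 35 C1–C18 epoxide (C17–C18 oxirane; dithianes at C7 C11 C15), via C15 lithio dithiane 33 (not isolated), via C17 chlorohydrin alkoxide 34 (not isolated)
Conditions: 23, t-BuLi, Et2O, −78 → −45 °C; 32, −78 → −25 °C; then 24 (3 equiv), HMPA, THF, −78 °C → rt
Reagents that add atoms: none
Why: Third linchpin cycle: lithio reagent 25, made afresh from 23 and t-BuLi, opens 32 at C14, O13 is silylated by the Brook shift and C17 comes from (S)-epichlorohydrin.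

Step 16
Reactants: 35 C1–C18 epoxide; 23 2-(tert-butyldimethylsilyl)-1,3-dithiane; 29 (R)-epichlorohydrin
Product: 38 C1–C22 epoxide (C21–C22 oxirane; dithianes at C7 C11 C15 C19), via C19 lithio dithiane 36 (not isolated), via C21 chlorohydrin alkoxide 37 (not isolated)
Conditions: 23, t-BuLi, Et2O, −78 → −45 °C; 35, −78 → −25 °C; then 29 (3 equiv), HMPA, THF, −78 °C → rt
Reagents that add atoms: none
Why: Fourth linchpin cycle: lithio reagent 25, made afresh from 23 and t-BuLi, opens 35 at C18, O17 is silylated by the Brook shift and C21 comes from (R)-epichlorohydrin.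

Step 17
Reactants: 38 C1–C22 epoxide; 23 2-(tert-butyldimethylsilyl)-1,3-dithiane; 22 C24–C28 epoxide
Product: 40 C1–C28 pentakis-dithiane alcohol (25-OH; C27 ketal), via C23 lithio dithiane 39 (not isolated)
Conditions: 23, t-BuLi, Et2O, −78 → −45 °C; 38, −78 → −25 °C; then 22 (2 equiv), HMPA, THF, −78 °C → rt
Reagents that add atoms: none
Why: The same linchpin coupling, begun by lithio reagent 25 made afresh from 23 and t-BuLi and ended by ketal epoxide 22, which is opened at C24; O21 is silylated by the Brook shift and O25 is left as the single free hydroxyl, ready for its own protecting group.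

Step 18
Reactants: 40 C1–C28 pentakis-dithiane alcohol
Product: 41 C1–C28 alcohol (25-OH; C27 ketal; all dithianes reduced to CH2)
Conditions: Raney Ni (W-2, large excess), H2 (1 atm), EtOH, rt → 50 °C
Reagents that add atoms: none
Why: Nickel-mediated hydrogenolysis of the C–S bonds converts the five dithianes into methylene groups; silyl ethers, ketal and the free alcohol are inert and no stereocentre is involved.

Step 19
Reactants: 41 C1–C28 alcohol
Product: 42 C25 PMB ether of the C1–C28 ketal
Conditions: NaH, 4-MeOC6H4CH2Cl, n-Bu4NI (cat.), THF/DMF, 0 °C → rt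
Reagents that add atoms: 4-methoxybenzyl chloride, COc1ccc(CCl)cc1
Why: Williamson etherification; the C25 benzyl-type ether is what directs the later boron aldol, and it is installed after desulfurisation so that it never meets the nickel.

Step 20
Reactants: 42 C25 PMB ether of the C1–C28 ketal
Product: 43 C1–C28 methyl ketone (27-oxo; 25-OPMB)
Conditions: PPTS (cat.), acetone/H2O (10:1), 45 °C
Reagents that add atoms: water, O
Why: Acid-catalysed ketal hydrolysis under conditions that should leave the silyl ethers and the PMB ether in place.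

Step 21
Reactants: 43 C1–C28 methyl ketone; 44 acrolein
Product: 46 C1–C30 aldol (29-hydroxy-27-ketone; terminal vinyl), via boron enolate 45 (not isolated)
Conditions: (c-Hex)2BCl, Et3N, Et2O, −78 → 0 °C; then 44, −78 °C; then MeOH, pH 7 buffer, H2O2, 0 °C
Reagents that add atoms: none
Why: Boron aldol of a β-alkoxy methyl ketone (Paterson aldol): the kinetic dicyclohexylboron enolate on the methyl side adds to acrolein with 1,5-anti induction from the C25 PMB ether, which should set C29 and install the vinyl group for ring closure.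

Step 22
Reactants: 46 C1–C30 aldol
Product: 47 C1–C30 27,29-anti diol
Conditions: Me4NBH(OAc)3, MeCN/AcOH (1:1), −30 °C
Reagents that add atoms: none
Why: Evans–Saksena reduction: the borohydride binds to O29 by acetoxy exchange and delivers hydride intramolecularly through a chair transition state, giving the 27,29-anti diol and hence the 25,27-syn relationship.

Step 23
Reactants: 47 C1–C30 27,29-anti diol
Product: 48 octakis-TBS ether (O1 O5 O9 O13 O17 O21 O27 O29; 25-OPMB)
Conditions: TBSOTf, 2,6-lutidine, CH2Cl2, −78 → 0 °C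
Reagents that add atoms: tert-butyldimethylsilyl trifluoromethanesulfonate, CC(C)(C)[Si](C)(C)OS(=O)(=O)C(F)(F)F
Why: Silylation of both secondary alcohols with the silyl triflate and a hindered base; the PMB ether and the existing silyl ethers are stable.

Step 24
Reactants: 48 octakis-TBS ether
Product: 49 C1 primary alcohol
Conditions: HF·pyridine, pyridine, THF, 0 °C
Reagents that add atoms: none
Why: Buffered HF·pyridine cleaves the unhindered primary silyl ether much faster than the seven secondary ones.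

Step 25
Reactants: 49 C1 primary alcohol
Product: 50 C1–C30 acid
Conditions: TEMPO (cat.), PhI(OAc)2, MeCN/pH 7 buffer, rt
Reagents that add atoms: water, O
Why: Nitroxyl-catalysed oxidation takes the primary alcohol through the aldehyde hydrate to the acid without touching the alkene, the PMB ether or the silyl ethers; C3 is β to the carbonyl and cannot epimerise.

Step 26
Reactants: 50 C1–C30 acid; 11 (4S,6R,7S)-4-[(4-methoxybenzyl)oxy]-7-methylundec-1-en-6-ol
Product: 52 diene ester (O35–C1 ester; vinyl groups at C29 and C32), via mixed anhydride 51 (not isolated)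
Conditions: 2,4,6-Cl3C6H2COCl, Et3N, THF, rt; then 11, DMAP, toluene, rt
Reagents that add atoms: none
Why: Yamaguchi esterification: the mixed anhydride is activated by DMAP and trapped by O35, the only free hydroxyl in either partner, so no selectivity problem arises.

Step 27
Reactants: 52 diene ester
Product: 53 macrocyclic alkene (C30=C31; E/Z mixture)
Conditions: second-generation Grubbs catalyst (H2IMes)(PCy3)Cl2Ru=CHPh (10 mol %), CH2Cl2 (1 mM), 40 °C
Reagents that add atoms: none
Why: Ring-closing olefin metathesis between the two monosubstituted alkenes at high dilution forms C30=C31 and the 36-membered ring with loss of ethylene; the alkene geometry is irrelevant because the bond is hydrogenated next.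

Step 28
Reactants: 53 macrocyclic alkene
Product: 54 heptakis-TBS macrolactone 25,33-diol
Conditions: H2 (1 atm), Pd(OH)2/C, EtOAc/EtOH, rt
Reagents that add atoms: none
Why: Heterogeneous hydrogenation saturates C30–C31 and hydrogenolyses both PMB ethers in one operation under neutral conditions that do not move the lactone.

Step 29
Reactants: 54 heptakis-TBS macrolactone 25,33-diol
Product: 55 CNP0225459.2
Conditions: HF·pyridine, pyridine, THF, 0 °C → rt
Reagents that add atoms: none
Why: Fluoride cleaves the seven secondary silyl ethers under mildly acidic conditions, which disfavour acyl migration from O35 to O33.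

## Compound list

1 | methyl (S)-3-hydroxy-2-methylpropanoate | OC[C@H](C)C(=O)OC | starting material
2 | methyl (S)-2-methyl-3-[(trifluoromethanesulfonyl)oxy]propanoate | O=S(=O)(OC[C@H](C)C(=O)OC)C(F)(F)F | intermediate
3 | methyl (S)-2-methylhexanoate | CCCC[C@H](C)C(=O)OC | intermediate
4 | (S)-2-methylhexanal | CCCC[C@H](C)C=O | intermediate
5 | (E)-1-methoxy-3-(trimethylsilyloxy)buta-1,3-diene | CO/C=C/C(=C)O[Si](C)(C)C | starting material
6 | (6R)-6-[(2S)-hexan-2-yl]-2-methoxy-4-[(trimethylsilyl)oxy]-5,6-dihydro-2H-pyran (acetal centre unassigned) | CCCC[C@H](C)[C@H]1CC(O[Si](C)(C)C)=CC(OC)O1 | intermediate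
7 | (R)-2-[(S)-hexan-2-yl]-2,3-dihydro-4H-pyran-4-one | CCCC[C@H](C)[C@H]1CC(=O)C=CO1 | intermediate
8 | (2R,4R)-2-[(S)-hexan-2-yl]-3,4-dihydro-2H-pyran-4-ol | CCCC[C@H](C)[C@H]1C[C@@H](O)C=CO1 | intermediate
9 | (2R,4R)-2-[(S)-hexan-2-yl]-4-[(4-methoxybenzyl)oxy]-3,4-dihydro-2H-pyran | CCCC[C@H](C)[C@H]1C[C@@H](OCc2ccc(OC)cc2)C=CO1 | intermediate
10 | (4R,6R)-6-[(S)-hexan-2-yl]-4-[(4-methoxybenzyl)oxy]oxan-2-ol (anomer mixture) | CCCC[C@H](C)[C@H]1C[C@@H](OCc2ccc(OC)cc2)CC(O)O1 | intermediate
11 | (4S,6R,7S)-4-[(4-methoxybenzyl)oxy]-7-methylundec-1-en-6-ol (C31–C40 with O35 free) | CCCC[C@H](C)[C@H](O)C[C@@H](OCc1ccc(OC)cc1)CC=C | intermediate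
12 | (R)-citronellol, (R)-3,7-dimethyloct-6-en-1-ol | CC(C)=CCC[C@@H](C)CCO | starting material
13 | (R)-tert-butyl[(3,7-dimethyloct-6-en-1-yl)oxy]dimethylsilane | CC(C)=CCC[C@@H](C)CCO[Si](C)(C)C(C)(C)C | intermediate
14 | (R)-6-[(tert-butyldimethylsilyl)oxy]-4-methylhexanal | O=CCC[C@@H](C)CCO[Si](C)(C)C(C)(C)C | intermediate
15 | (2R,4S)-6-[(tert-butyldimethylsilyl)oxy]-2-chloro-4-methylhexanal | O=C[C@H](Cl)C[C@@H](C)CCO[Si](C)(C)C(C)(C)C | intermediate
16 | (2R,4S)-6-[(tert-butyldimethylsilyl)oxy]-2-chloro-4-methylhexan-1-ol | OC[C@H](Cl)C[C@@H](C)CCO[Si](C)(C)C(C)(C)C | intermediate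
17 | tert-butyldimethyl{(3S)-3-methyl-4-[(2S)-oxiran-2-yl]butoxy}silane (C1–C6 epoxide; C3 and C5 as in the target) | C1[C@@H](O1)C[C@@H](C)CCO[Si](C)(C)C(C)(C)C | intermediate
18 | ethyl 3-(2-methyl-1,3-dioxolan-2-yl)propanoate | CCOC(=O)CCC1(C)OCCO1 | starting material
19 | 3-(2-methyl-1,3-dioxolan-2-yl)propanal | O=CCCC1(C)OCCO1 | intermediate
20 | (S)-2-chloro-3-(2-methyl-1,3-dioxolan-2-yl)propanal | CC1(OCCO1)C[C@H](Cl)C=O | intermediate
21 | (S)-2-chloro-3-(2-methyl-1,3-dioxolan-2-yl)propan-1-ol | CC1(OCCO1)C[C@H](Cl)CO | intermediate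
22 | (R)-2-methyl-2-(oxiran-2-ylmethyl)-1,3-dioxolane (C24–C28 epoxide; C25 as in the target) | CC1(OCCO1)C[C@@H]2CO2 | intermediate
23 | 2-(tert-butyldimethylsilyl)-1,3-dithiane | CC(C)(C)[Si](C)(C)C1SCCCS1 | starting material
24 | (S)-epichlorohydrin, (S)-2-(chloromethyl)oxirane | ClC[C@@H]1CO1 | starting material
25 | 2-lithio-2-(tert-butyldimethylsilyl)-1,3-dithiane | [Li]C1([Si](C)(C)C(C)(C)C)SCCCS1 | intermediate
26 | C1–C7 lithio dithiane: 2-lithio-1,3-dithiane at C7, OTBS at C1 and C5 | [Li]C1(SCCCS1)C[C@@H](O[Si](C)(C)C(C)(C)C)C[C@@H](C)CCO[Si](C)(C)C(C)(C)C | intermediate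
27 | C1–C10 chlorohydrin lithium alkoxide: 10-chloro, 9-OLi, C7 dithiane, OTBS at C1 and C5 | ClC[C@@H](O[Li])CC1(SCCCS1)C[C@@H](O[Si](C)(C)C(C)(C)C)C[C@@H](C)CCO[Si](C)(C)C(C)(C)C | intermediate
28 | C1–C10 epoxide: 9,10-epoxy-3-methyldecane-1,5-diol bis-TBS ether with a 1,3-dithiane at C7 (C3, C5, C9 as in the target) | C1[C@@H](O1)CC2(SCCCS2)C[C@@H](O[Si](C)(C)C(C)(C)C)C[C@@H](C)CCO[Si](C)(C)C(C)(C)C | intermediate
29 | (R)-epichlorohydrin, (R)-2-(chloromethyl)oxirane | ClC[C@H]1CO1 | starting material
30 | C1–C11 lithio dithiane: 2-lithio-1,3-dithiane at C11, dithiane at C7, OTBS at C1, C5, C9 | [Li]C1(SCCCS1)C[C@@H](O[Si](C)(C)C(C)(C)C)CC2(SCCCS2)C[C@@H](O[Si](C)(C)C(C)(C)C)C[C@@H](C)CCO[Si](C)(C)C(C)(C)C | intermediate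
31 | C1–C14 chlorohydrin lithium alkoxide: 14-chloro, 13-OLi, dithianes at C7 and C11 | ClC[C@H](O[Li])CC1(SCCCS1)C[C@@H](O[Si](C)(C)C(C)(C)C)CC2(SCCCS2)C[C@@H](O[Si](C)(C)C(C)(C)C)C[C@@H](C)CCO[Si](C)(C)C(C)(C)C | intermediate
32 | C1–C14 epoxide: 13,14-epoxide, dithianes at C7 and C11, OTBS at C1, C5, C9 (C3, C5, C9, C13 as in the target) | C1[C@H](O1)CC2(SCCCS2)C[C@@H](O[Si](C)(C)C(C)(C)C)CC2(SCCCS2)C[C@@H](O[Si](C)(C)C(C)(C)C)C[C@@H](C)CCO[Si](C)(C)C(C)(C)C | intermediate
33 | C1–C15 lithio dithiane: 2-lithio-1,3-dithiane at C15, dithianes at C7 and C11, OTBS at C1, C5, C9, C13 | [Li]C1(SCCCS1)C[C@H](O[Si](C)(C)C(C)(C)C)CC2(SCCCS2)C[C@@H](O[Si](C)(C)C(C)(C)C)CC2(SCCCS2)C[C@@H](O[Si](C)(C)C(C)(C)C)C[C@@H](C)CCO[Si](C)(C)C(C)(C)C | intermediate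
34 | C1–C18 chlorohydrin lithium alkoxide: 18-chloro, 17-OLi, dithianes at C7, C11, C15 | ClC[C@@H](O[Li])CC1(SCCCS1)C[C@H](O[Si](C)(C)C(C)(C)C)CC2(SCCCS2)C[C@@H](O[Si](C)(C)C(C)(C)C)CC2(SCCCS2)C[C@@H](O[Si](C)(C)C(C)(C)C)C[C@@H](C)CCO[Si](C)(C)C(C)(C)C | intermediate
35 | C1–C18 epoxide: 17,18-epoxide, dithianes at C7, C11, C15, OTBS at C1, C5, C9, C13 (stereocentres as in the target) | C1[C@@H](O1)CC2(SCCCS2)C[C@H](O[Si](C)(C)C(C)(C)C)CC2(SCCCS2)C[C@@H](O[Si](C)(C)C(C)(C)C)CC2(SCCCS2)C[C@@H](O[Si](C)(C)C(C)(C)C)C[C@@H](C)CCO[Si](C)(C)C(C)(C)C | intermediate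
36 | C1–C19 lithio dithiane: 2-lithio-1,3-dithiane at C19, dithianes at C7, C11, C15, OTBS at C1, C5, C9, C13, C17 | [Li]C1(SCCCS1)C[C@@H](O[Si](C)(C)C(C)(C)C)CC2(SCCCS2)C[C@H](O[Si](C)(C)C(C)(C)C)CC2(SCCCS2)C[C@@H](O[Si](C)(C)C(C)(C)C)CC2(SCCCS2)C[C@@H](O[Si](C)(C)C(C)(C)C)C[C@@H](C)CCO[Si](C)(C)C(C)(C)C | intermediate
37 | C1–C22 chlorohydrin lithium alkoxide: 22-chloro, 21-OLi, dithianes at C7, C11, C15, C19 | ClC[C@H](O[Li])CC1(SCCCS1)C[C@@H](O[Si](C)(C)C(C)(C)C)CC2(SCCCS2)C[C@H](O[Si](C)(C)C(C)(C)C)CC2(SCCCS2)C[C@@H](O[Si](C)(C)C(C)(C)C)CC2(SCCCS2)C[C@@H](O[Si](C)(C)C(C)(C)C)C[C@@H](C)CCO[Si](C)(C)C(C)(C)C | intermediate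
38 | C1–C22 epoxide: 21,22-epoxide, dithianes at C7, C11, C15, C19, OTBS at C1, C5, C9, C13, C17 (stereocentres as in the target) | C1[C@H](O1)CC2(SCCCS2)C[C@@H](O[Si](C)(C)C(C)(C)C)CC2(SCCCS2)C[C@H](O[Si](C)(C)C(C)(C)C)CC2(SCCCS2)C[C@@H](O[Si](C)(C)C(C)(C)C)CC2(SCCCS2)C[C@@H](O[Si](C)(C)C(C)(C)C)C[C@@H](C)CCO[Si](C)(C)C(C)(C)C | intermediate
39 | C1–C23 lithio dithiane: 2-lithio-1,3-dithiane at C23, dithianes at C7, C11, C15, C19, OTBS at C1, C5, C9, C13, C17, C21 | [Li]C1(SCCCS1)C[C@H](O[Si](C)(C)C(C)(C)C)CC2(SCCCS2)C[C@@H](O[Si](C)(C)C(C)(C)C)CC2(SCCCS2)C[C@H](O[Si](C)(C)C(C)(C)C)CC2(SCCCS2)C[C@@H](O[Si](C)(C)C(C)(C)C)CC2(SCCCS2)C[C@@H](O[Si](C)(C)C(C)(C)C)C[C@@H](C)CCO[Si](C)(C)C(C)(C)C | intermediate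
40 | C1–C28 pentakis-dithiane alcohol: 25-OH, C27 ethylene ketal, dithianes at C7, C11, C15, C19, C23, OTBS at C1, C5, C9, C13, C17, C21 | CC1(OCCO1)C[C@@H](O)CC2(SCCCS2)C[C@H](O[Si](C)(C)C(C)(C)C)CC2(SCCCS2)C[C@@H](O[Si](C)(C)C(C)(C)C)CC2(SCCCS2)C[C@H](O[Si](C)(C)C(C)(C)C)CC2(SCCCS2)C[C@@H](O[Si](C)(C)C(C)(C)C)CC2(SCCCS2)C[C@@H](O[Si](C)(C)C(C)(C)C)C[C@@H](C)CCO[Si](C)(C)C(C)(C)C | intermediate
41 | C1–C28 alcohol: 25-OH, C27 ethylene ketal, OTBS at C1, C5, C9, C13, C17, C21, saturated chain | CC1(OCCO1)C[C@@H](O)CCC[C@H](O[Si](C)(C)C(C)(C)C)CCC[C@@H](O[Si](C)(C)C(C)(C)C)CCC[C@H](O[Si](C)(C)C(C)(C)C)CCC[C@@H](O[Si](C)(C)C(C)(C)C)CCC[C@@H](O[Si](C)(C)C(C)(C)C)C[C@@H](C)CCO[Si](C)(C)C(C)(C)C | intermediate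
42 | C1–C28 ketal with 25-OPMB and OTBS at C1, C5, C9, C13, C17, C21 | CC1(OCCO1)C[C@@H](OCc2ccc(OC)cc2)CCC[C@H](O[Si](C)(C)C(C)(C)C)CCC[C@@H](O[Si](C)(C)C(C)(C)C)CCC[C@H](O[Si](C)(C)C(C)(C)C)CCC[C@@H](O[Si](C)(C)C(C)(C)C)CCC[C@@H](O[Si](C)(C)C(C)(C)C)C[C@@H](C)CCO[Si](C)(C)C(C)(C)C | intermediate
43 | C1–C28 methyl ketone: 27-oxo, 25-OPMB, OTBS at C1, C5, C9, C13, C17, C21 | CC(=O)C[C@@H](OCc1ccc(OC)cc1)CCC[C@H](O[Si](C)(C)C(C)(C)C)CCC[C@@H](O[Si](C)(C)C(C)(C)C)CCC[C@H](O[Si](C)(C)C(C)(C)C)CCC[C@@H](O[Si](C)(C)C(C)(C)C)CCC[C@@H](O[Si](C)(C)C(C)(C)C)C[C@@H](C)CCO[Si](C)(C)C(C)(C)C | intermediate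
44 | acrolein, prop-2-enal | C=CC=O | starting material
45 | dicyclohexylboron enolate of 43 (C27=C28 enol borinate) | C=C(OB(C1CCCCC1)C1CCCCC1)C[C@@H](OCc1ccc(OC)cc1)CCC[C@H](O[Si](C)(C)C(C)(C)C)CCC[C@@H](O[Si](C)(C)C(C)(C)C)CCC[C@H](O[Si](C)(C)C(C)(C)C)CCC[C@@H](O[Si](C)(C)C(C)(C)C)CCC[C@@H](O[Si](C)(C)C(C)(C)C)C[C@@H](C)CCO[Si](C)(C)C(C)(C)C | intermediate
46 | C1–C30 aldol: 29-hydroxy-27-oxo, vinyl at C29, 25-OPMB, OTBS at C1, C5, C9, C13, C17, C21 | C=C[C@H](O)CC(=O)C[C@@H](OCc1ccc(OC)cc1)CCC[C@H](O[Si](C)(C)C(C)(C)C)CCC[C@@H](O[Si](C)(C)C(C)(C)C)CCC[C@H](O[Si](C)(C)C(C)(C)C)CCC[C@@H](O[Si](C)(C)C(C)(C)C)CCC[C@@H](O[Si](C)(C)C(C)(C)C)C[C@@H](C)CCO[Si](C)(C)C(C)(C)C | intermediate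
47 | C1–C30 27,29-anti diol: vinyl at C29, 25-OPMB, OTBS at C1, C5, C9, C13, C17, C21 | C=C[C@H](O)C[C@@H](O)C[C@@H](OCc1ccc(OC)cc1)CCC[C@H](O[Si](C)(C)C(C)(C)C)CCC[C@@H](O[Si](C)(C)C(C)(C)C)CCC[C@H](O[Si](C)(C)C(C)(C)C)CCC[C@@H](O[Si](C)(C)C(C)(C)C)CCC[C@@H](O[Si](C)(C)C(C)(C)C)C[C@@H](C)CCO[Si](C)(C)C(C)(C)C | intermediate
48 | C1–C30 octakis-TBS ether: OTBS at C1, C5, C9, C13, C17, C21, C27, C29; 25-OPMB; vinyl at C29 | C=C[C@H](O[Si](C)(C)C(C)(C)C)C[C@@H](O[Si](C)(C)C(C)(C)C)C[C@@H](OCc1ccc(OC)cc1)CCC[C@H](O[Si](C)(C)C(C)(C)C)CCC[C@@H](O[Si](C)(C)C(C)(C)C)CCC[C@H](O[Si](C)(C)C(C)(C)C)CCC[C@@H](O[Si](C)(C)C(C)(C)C)CCC[C@@H](O[Si](C)(C)C(C)(C)C)C[C@@H](C)CCO[Si](C)(C)C(C)(C)C | intermediate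
49 | C1–C30 primary alcohol: 1-OH; OTBS at C5, C9, C13, C17, C21, C27, C29; 25-OPMB | C=C[C@H](O[Si](C)(C)C(C)(C)C)C[C@@H](O[Si](C)(C)C(C)(C)C)C[C@@H](OCc1ccc(OC)cc1)CCC[C@H](O[Si](C)(C)C(C)(C)C)CCC[C@@H](O[Si](C)(C)C(C)(C)C)CCC[C@H](O[Si](C)(C)C(C)(C)C)CCC[C@@H](O[Si](C)(C)C(C)(C)C)CCC[C@@H](O[Si](C)(C)C(C)(C)C)C[C@@H](C)CCO | intermediate
50 | C1–C30 acid: C1 carboxylic acid; OTBS at C5, C9, C13, C17, C21, C27, C29; 25-OPMB; vinyl at C29 | C=C[C@H](O[Si](C)(C)C(C)(C)C)C[C@@H](O[Si](C)(C)C(C)(C)C)C[C@@H](OCc1ccc(OC)cc1)CCC[C@H](O[Si](C)(C)C(C)(C)C)CCC[C@@H](O[Si](C)(C)C(C)(C)C)CCC[C@H](O[Si](C)(C)C(C)(C)C)CCC[C@@H](O[Si](C)(C)C(C)(C)C)CCC[C@@H](O[Si](C)(C)C(C)(C)C)C[C@@H](C)CC(=O)O | intermediate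
51 | mixed anhydride of 50 with 2,4,6-trichlorobenzoic acid | C=C[C@H](O[Si](C)(C)C(C)(C)C)C[C@@H](O[Si](C)(C)C(C)(C)C)C[C@@H](OCc1ccc(OC)cc1)CCC[C@H](O[Si](C)(C)C(C)(C)C)CCC[C@@H](O[Si](C)(C)C(C)(C)C)CCC[C@H](O[Si](C)(C)C(C)(C)C)CCC[C@@H](O[Si](C)(C)C(C)(C)C)CCC[C@@H](O[Si](C)(C)C(C)(C)C)C[C@@H](C)CC(=O)OC(=O)c1c(Cl)cc(Cl)cc1Cl | intermediate
52 | diene ester: ester of acid 50 with O35 of alcohol 11 | CCCC[C@H](C)[C@H](OC(=O)C[C@H](C)C[C@H](O[Si](C)(C)C(C)(C)C)CCC[C@H](O[Si](C)(C)C(C)(C)C)CCC[C@@H](O[Si](C)(C)C(C)(C)C)CCC[C@H](O[Si](C)(C)C(C)(C)C)CCC[C@@H](O[Si](C)(C)C(C)(C)C)CCC[C@H](OCc1ccc(OC)cc1)C[C@H](O[Si](C)(C)C(C)(C)C)C[C@@H](O[Si](C)(C)C(C)(C)C)C=C)C[C@@H](OCc1ccc(OC)cc1)CC=C | intermediate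
53 | 36-membered macrolactone with C30=C31 alkene (E/Z mixture); OTBS at C5, C9, C13, C17, C21, C27, C29; OPMB at C25 and C33 | CCCC[C@H](C)[C@H]1C[C@@H](OCc2ccc(OC)cc2)CC=C[C@H](O[Si](C)(C)C(C)(C)C)C[C@@H](O[Si](C)(C)C(C)(C)C)C[C@@H](OCc2ccc(OC)cc2)CCC[C@H](O[Si](C)(C)C(C)(C)C)CCC[C@@H](O[Si](C)(C)C(C)(C)C)CCC[C@H](O[Si](C)(C)C(C)(C)C)CCC[C@@H](O[Si](C)(C)C(C)(C)C)CCC[C@@H](O[Si](C)(C)C(C)(C)C)C[C@@H](C)CC(=O)O1 | intermediate
54 | saturated macrolactone 25,33-diol with OTBS at C5, C9, C13, C17, C21, C27, C29 | CCCC[C@H](C)[C@H]1C[C@@H](O)CCC[C@H](O[Si](C)(C)C(C)(C)C)C[C@@H](O[Si](C)(C)C(C)(C)C)C[C@@H](O)CCC[C@H](O[Si](C)(C)C(C)(C)C)CCC[C@@H](O[Si](C)(C)C(C)(C)C)CCC[C@H](O[Si](C)(C)C(C)(C)C)CCC[C@@H](O[Si](C)(C)C(C)(C)C)CCC[C@@H](O[Si](C)(C)C(C)(C)C)C[C@@H](C)CC(=O)O1 | intermediate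
55 | CNP0225459.2, (4R,6R,10R,14S,18S,22R,26S,28S,30S,34S,36R)-36-[(2S)-hexan-2-yl]-6,10,14,18,22,26,28,30,34-nonahydroxy-4-methyl-1-oxacyclohexatriacontan-2-one | CCCC[C@H](C)[C@H]1C[C@@H](O)CCC[C@H](O)C[C@@H](O)C[C@@H](O)CCC[C@H](O)CCC[C@@H](O)CCC[C@H](O)CCC[C@@H](O)CCC[C@@H](O)C[C@@H](C)CC(=O)O1 | target

## Step count and least certain steps

Total: 29 steps. Longest linear sequence: 20 steps (12 to 55 through steps 8–10 and 13–29).

Step 3 (key step). Facial control may be incomplete because the catalyst has to act against the Felkin preference of the aldehyde; the α-centre of 4 may also epimerise on the Lewis acid, and turnover may be slow with an α-branched aldehyde. Fallback, setting out from 4 and returning at 7: an auxiliary-controlled acetate aldol of 4 with N-acetyl-(S)-4-isopropyl-1,3-thiazolidine-2-thione (TiCl4, i-Pr2NEt; or the mirror-image auxiliary, whichever gives 35R) should give (S)-4-isopropyl-3-[(3R,4S)-3-hydroxy-4-methyloctanoyl]-1,3-thiazolidine-2-thione F1. Displacement of the auxiliary with N,O-dimethylhydroxylamine gives (3R,4S)-3-hydroxy-N-methoxy-N,4-dimethyloctanamide F2. Excess ethynylmagnesium bromide gives (5R,6S)-5-hydroxy-6-methyldec-1-yn-3-one F3. A 6-endo cyclisation of the hydroxyl onto the ynone (AuCl(PPh3)/AgOTf, cat.) closes the same dihydropyranone 7.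

Step 10 (and its mirror, step 12). The chlorination may proceed with the wrong or an insufficient sense of induction, the α-chloro aldehyde may racemise before reduction, or epoxide closure may be incomplete. Fallback, setting out from 14 and returning at 17: D-proline-catalysed α-aminoxylation with nitrosobenzene followed by NaBH4 should give (2S,4S)-6-[(tert-butyldimethylsilyl)oxy]-4-methyl-2-[(phenylamino)oxy]hexan-1-ol F4. Cleavage of the N–O bond (Zn, AcOH) gives (2S,4S)-6-[(tert-butyldimethylsilyl)oxy]-4-methylhexane-1,2-diol F5. Selective primary tosylation (TsCl, Bu2SnO cat., Et3N) gives (2S,4S)-6-[(tert-butyldimethylsilyl)oxy]-2-hydroxy-4-methylhexyl 4-methylbenzenesulfonate F6, and K2CO3 in MeOH closes epoxide 17 with retention at C5. The same sequence with L-proline would serve for 22.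

Step 18. Hydrogenolysis of five hindered dithianes in one molecule may stall through sulfur poisoning of the nickel surface, leaving partly desulfurised material, and basic nickel may erode silyl ethers on long exposure. Fallback, setting out from 40 and returning at 41: the mechanism is changed from surface hydrogenolysis to electron transfer, using lithium in ethylamine/THF at −78 °C, which cleaves both C–S bonds of each dithiane and leaves silyl ethers, ketal and the alcohol; no new compound is made.

Step 27. At a ring size of 36, intermolecular metathesis (oligomerisation) may compete with ring closure, and ruthenium hydrides may isomerise the terminal alkenes and give ring-contracted products. Fallback, setting out from 50 and 11 and returning at 53: the order of bond formation is reversed. Cross-metathesis of acid 50 with an excess of alcohol 11 (second-generation Grubbs catalyst) should give the seco hydroxy acid F7, in which the slow-dimerising allylic ether alkene of 50 pairs with the unhindered alkene of 11. Yamaguchi macrolactonisation of F7 at high dilution then gives 53 as its E isomer.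

## Further compounds

F1 | step 3 | (S)-4-isopropyl-3-[(3R,4S)-3-hydroxy-4-methyloctanoyl]-1,3-thiazolidine-2-thione | CCCC[C@H](C)[C@H](O)CC(=O)N1C(=S)SC[C@@H]1C(C)C
F2 | step 3 | (3R,4S)-3-hydroxy-N-methoxy-N,4-dimethyloctanamide | CCCC[C@H](C)[C@H](O)CC(=O)N(C)OC
F3 | step 3 | (5R,6S)-5-hydroxy-6-methyldec-1-yn-3-one | CCCC[C@H](C)[C@H](O)CC(=O)C#C
F4 | step 10 | (2S,4S)-6-[(tert-butyldimethylsilyl)oxy]-4-methyl-2-[(phenylamino)oxy]hexan-1-ol | OC[C@@H](ONc1ccccc1)C[C@@H](C)CCO[Si](C)(C)C(C)(C)C
F5 | step 10 | (2S,4S)-6-[(tert-butyldimethylsilyl)oxy]-4-methylhexane-1,2-diol | OC[C@@H](O)C[C@@H](C)CCO[Si](C)(C)C(C)(C)C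
F6 | step 10 | (2S,4S)-6-[(tert-butyldimethylsilyl)oxy]-2-hydroxy-4-methylhexyl 4-methylbenzenesulfonate | Cc1ccc(cc1)S(=O)(=O)OC[C@@H](O)C[C@@H](C)CCO[Si](C)(C)C(C)(C)C
F0 | step 18 | none | none
F7 | step 27 | seco hydroxy acid: C1 acid, (E)-C30=C31 alkene, 35-OH, OPMB at C25 and C33, OTBS at C5, C9, C13, C17, C21, C27, C29 | CCCC[C@H](C)[C@H](O)C[C@@H](OCc1ccc(OC)cc1)C/C=C/[C@H](O[Si](C)(C)C(C)(C)C)C[C@@H](O[Si](C)(C)C(C)(C)C)C[C@@H](OCc1ccc(OC)cc1)CCC[C@H](O[Si](C)(C)C(C)(C)C)CCC[C@@H](O[Si](C)(C)C(C)(C)C)CCC[C@H](O[Si](C)(C)C(C)(C)C)CCC[C@@H](O[Si](C)(C)C(C)(C)C)CCC[C@@H](O[Si](C)(C)C(C)(C)C)C[C@@H](C)CC(=O)O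
A1 | alternative 1 | C2-symmetric (E,E)-diene tetraol bis-pivalate spanning C5–C25 | CC(C)(C)C(=O)OCCCC[C@H](O)/C=C/C[C@@H](O)CCC[C@H](O)C/C=C/[C@@H](O)CCCCOC(=O)C(C)(C)C
A2 | alternative 2 | 14,15-didehydro macrolactone with nine TBS ethers | CCCC[C@H](C)[C@H]1C[C@@H](O[Si](C)(C)C(C)(C)C)CCC[C@H](O[Si](C)(C)C(C)(C)C)C[C@@H](O[Si](C)(C)C(C)(C)C)C[C@@H](O[Si](C)(C)C(C)(C)C)CCC[C@H](O[Si](C)(C)C(C)(C)C)CCC[C@@H](O[Si](C)(C)C(C)(C)C)CC#C[C@H](O[Si](C)(C)C(C)(C)C)CCC[C@@H](O[Si](C)(C)C(C)(C)C)CCC[C@@H](O[Si](C)(C)C(C)(C)C)C[C@@H](C)CC(=O)O1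
A3 | alternative 2 | molybdenum alkylidyne Mo(CC6H4OMe)(OSiPh3)3 | COc1ccc(cc1)C#[Mo](O[Si](c1ccccc1)(c1ccccc1)c1ccccc1)(O[Si](c1ccccc1)(c1ccccc1)c1ccccc1)O[Si](c1ccccc1)(c1ccccc1)c1ccccc1
A4 | alternative 3 | (4R,6S)-6-(chloromethyl)oxane-2,4-diol | ClC[C@@H]1C[C@@H](O)CC(O)O1
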